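**Strategy.** The cyclohexene ring (C1 OMe, C2=C3 with CH2OBz on C3, C4 OH, C5 OBz, C6 OH) is opened between C4 and C5, the two neighbouring oxygen-bearing carbons. Both are carbonyl carbons in the precursor, so their union is a like-polarity coupling: SmI2 turns the (Z)-enal carbonyl of an acyclic enedial into a ketyl that adds to the second aldehyde and closes the six-membered ring as a 1,2-diol in one operation. The precursor, (2Z,4S,5R)-4-methoxy-5-(triethylsilyloxy)hex-2-enedial, draws C1 and C6 from L-threonate. The C3 hydroxymethyl branch is added afterwards by a Morita–Baylis–Hillman reaction, and C4 is reset by oxidation and Luche reduction.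

Key step: step 8

Remark: methyl 3,4-O-isopropylidene-L-threonate and methyl bis(2,2,2-trifluoroethyl)phosphonoacetate are taken as purchasable; positions C1–C6 cited in the text are those of the overview, while systematic names use their own locants.

Step 1
Reactants: 1 methyl (2R)-2-[(4S)-2,2-dimethyl-1,3-dioxolan-4-yl]-2-hydroxyacetate (methyl 3,4-O-isopropylidene-L-threonate)
Product: 2 methyl (2R)-2-[(4S)-2,2-dimethyl-1,3-dioxolan-4-yl]-2-methoxyacetate
Conditions: MeI, Ag2O, MS 4 Å, Et2O, rt, dark
Reagents that add atoms: iodomethane CI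
Why: Purdie-type O-methylation with Ag2O/MeI is non-basic, so the α-stereocentre should not enolise and the β-oxygen should not be eliminated; no new stereocentre is formed.

Step 2
Reactants: 2 methyl (2R)-2-[(4S)-2,2-dimethyl-1,3-dioxolan-4-yl]-2-methoxyacetate
Product: 3 (2R)-2-[(4S)-2,2-dimethyl-1,3-dioxolan-4-yl]-2-methoxyacetaldehyde
Conditions: i-Bu2AlH (1.1 equiv), CH2Cl2, −78 °C; MeOH, aq. potassium sodium tartrate
Reagents that add atoms: none
Why: Partial reduction of an α-alkoxy ester with i-Bu2AlH at −78 °C should stop at the aluminium hemiacetal and release the aldehyde on work-up; the crude aldehyde is used at once to avoid epimerisation.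

Step 3
Reactants: 3 (2R)-2-[(4S)-2,2-dimethyl-1,3-dioxolan-4-yl]-2-methoxyacetaldehyde
Product: 4 methyl (2Z,4S)-4-[(4S)-2,2-dimethyl-1,3-dioxolan-4-yl]-4-methoxybut-2-enoate
Conditions: methyl bis(2,2,2-trifluoroethyl)phosphonoacetate, KN(SiMe3)2, 18-crown-6, THF, −78 °C; then 3
Reagents that add atoms: methyl bis(2,2,2-trifluoroethyl)phosphonoacetate COC(=O)CP(=O)(OCC(F)(F)F)OCC(F)(F)F
Why: Still–Gennari olefination of an α-alkoxy aldehyde should give the (Z)-enoate under kinetic control, which fixes the cis relation between C1 and the future C4 carbonyl.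

Step 4
Reactants: 4 methyl (2Z,4S)-4-[(4S)-2,2-dimethyl-1,3-dioxolan-4-yl]-4-methoxybut-2-enoate
Product: 5 (2Z,4S)-4-[(4S)-2,2-dimethyl-1,3-dioxolan-4-yl]-4-methoxybut-2-en-1-ol
Conditions: i-Bu2AlH (2.5 equiv), CH2Cl2, −78 °C
Reagents that add atoms: none
Why: 1,2-Reduction of the enoate with i-Bu2AlH should give the (Z)-allylic alcohol without touching alkene geometry or acetonide, and it is done before acetonide removal so that the (Z)-ester cannot lactonise.

Step 5
Reactants: 5 (2Z,4S)-4-[(4S)-2,2-dimethyl-1,3-dioxolan-4-yl]-4-methoxybut-2-en-1-ol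
Product: 6 (2S,3S,4Z)-3-methoxyhex-4-ene-1,2,6-triol
Conditions: AcOH/H2O (4:1), 40 °C
Reagents that add atoms: none
Why: Mild aqueous acid hydrolysis of the terminal acetonide should leave the methyl ether and the (Z)-allylic alcohol untouched.

Step 6
Reactants: 6 (2S,3S,4Z)-3-methoxyhex-4-ene-1,2,6-triol
Product: 7 (2S,3S,4Z)-3-methoxy-1,2,6-tris(triethylsilyloxy)hex-4-ene
Conditions: Et3SiCl, imidazole, DMF, 0 °C to rt
Reagents that add atoms: chlorotriethylsilane CC[Si](Cl)(CC)CC
Why: Exhaustive silylation should give two primary silyl ethers that act as latent aldehydes and one secondary silyl ether that protects the future C6 hydroxyl.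

Step 7
Reactants: 7 (2S,3S,4Z)-3-methoxy-1,2,6-tris(triethylsilyloxy)hex-4-ene
Product: 8 (2Z,4S,5R)-4-methoxy-5-(triethylsilyloxy)hex-2-enedial
Conditions: (COCl)2, DMSO, CH2Cl2, −78 to −35 °C; i-Pr2NEt, −78 to −20 °C; used crude
Reagents that add atoms: none
Why: Swern oxidation applied to silyl ethers should cleave and oxidise the two unhindered primary triethylsilyl ethers in place while the hindered secondary one stays; the bulky amine and low temperature are meant to preserve the (Z)-enal and the α-silyloxy stereocentre.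

Step 8
Reactants: 8 (2Z,4S,5R)-4-methoxy-5-(triethylsilyloxy)hex-2-enedial
Product: 9 (1R,2R,5S,6S)-5-methoxy-6-(triethylsilyloxy)cyclohex-3-ene-1,2-diol (1,2-cis diol; the C5 hydroxyl of the overview numbering trans to the silyloxy group)
Conditions: SmI2 (2.2 equiv), THF, −78 °C, slow addition of 8, high dilution, no proton source; then aq. NaHCO3
Reagents that add atoms: none
Why: Intramolecular pinacol coupling: SmI2 should reduce the conjugated, more easily reduced enal to an allylic ketyl whose carbonyl carbon (C4) adds to the C5 aldehyde held on the same trivalent samarium centre, and a second equivalent reduces the resulting oxygen radical to the diolate. The closest known reaction type is the SmI2 pinacol cyclisation of sugar-derived 1,6-dialdehydes to cyclohexane-1,2-diols. The six-membered ring closes in the 6-exo-trig mode, the (Z)-alkene holding both carbonyls within reach. The C5 centre is controlled by the adjacent C6 silyloxy group (new C–O bond anti to it, minimising dipole and steric repulsion), and the C4 centre by chelation of both oxygens to one samarium (cis-diol); C4 is oxidised in the next step, so only C5 has to be right. The step needs carbonyl-to-carbonyl coupling to outrun a second electron transfer to the ketyl (which would expel the C1 methoxy group) and intermolecular dimerisation; coupling through the β-carbon would give a four-membered ring and is excluded, and low temperature, dilution and the absence of a proton source should secure the rest.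

Step 9
Reactants: 9 (1R,2R,5S,6S)-5-methoxy-6-(triethylsilyloxy)cyclohex-3-ene-1,2-diol
Product: 10 (4S,5S,6S)-6-hydroxy-4-methoxy-5-(triethylsilyloxy)cyclohex-2-en-1-one
Conditions: MnO2 (excess), CH2Cl2, rt
Reagents that add atoms: none
Why: Chemoselective allylic oxidation with MnO2 should convert only the C4 hydroxyl into the enone carbonyl and leave the saturated C5 hydroxyl alone, so either C4 epimer from step 8 converges here.

Step 10
Reactants: 10 (4S,5S,6S)-6-hydroxy-4-methoxy-5-(triethylsilyloxy)cyclohex-2-en-1-one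
Product: 11 (4S,5S,6S)-6-hydroxy-2-(hydroxymethyl)-4-methoxy-5-(triethylsilyloxy)cyclohex-2-en-1-one
Conditions: 37% aq. HCHO, DMAP (0.3 equiv), THF/H2O, rt
Reagents that add atoms: formaldehyde C=O
Why: Morita–Baylis–Hillman reaction: DMAP adds to the enone β-carbon, the enolate traps formaldehyde at the α-carbon (C3) and DMAP is expelled, the established α-hydroxymethylation of 4-oxygenated cyclohex-2-enones; no stereocentre is formed.

Step 11
Reactants: 11 (4S,5S,6S)-6-hydroxy-2-(hydroxymethyl)-4-methoxy-5-(triethylsilyloxy)cyclohex-2-en-1-one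
Product: 12 [(3S,4R,5S)-5-(benzoyloxy)-3-methoxy-6-oxo-4-(triethylsilyloxy)cyclohex-1-en-1-yl]methyl benzoate
Conditions: BzCl (2.5 equiv), pyridine, DMAP (cat.), CH2Cl2, 0 °C
Reagents that add atoms: benzoyl chloride O=C(Cl)c1ccccc1
Why: Acylation of the only two free hydroxyls (primary allylic and the C5 ketol hydroxyl) should install both benzoates at once, with no regiochemical question because C6 is silylated and C4 is a ketone.

Step 12
Reactants: 12 [(3S,4R,5S)-5-(benzoyloxy)-3-methoxy-6-oxo-4-(triethylsilyloxy)cyclohex-1-en-1-yl]methyl benzoate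
Product: 14 [(3S,4R,5R,6S)-5-(benzoyloxy)-4,6-dihydroxy-3-methoxycyclohex-1-en-1-yl]methyl benzoate (target), via silyl ether 13 (not isolated)
Conditions: NaBH4, CeCl3·7H2O, MeOH, −78 °C; then 1 M aq. HCl, 0 °C
Reagents that add atoms: none
Why: Luche reduction should give clean 1,2-addition, with axial hydride attack on the half-chair (all substituents pseudo-equatorial) placing the new C4 hydroxyl trans to the C5 benzoate, the usual outcome for 6-oxygenated cyclohex-2-enones; acidification of the same solution should then cleave the triethylsilyl ether without acyl migration.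

**Compound list**

1 | methyl (2R)-2-[(4S)-2,2-dimethyl-1,3-dioxolan-4-yl]-2-hydroxyacetate (methyl 3,4-O-isopropylidene-L-threonate) | COC(=O)[C@H](O)[C@@H]1COC(C)(C)O1 | starting material
2 | methyl (2R)-2-[(4S)-2,2-dimethyl-1,3-dioxolan-4-yl]-2-methoxyacetate | COC(=O)[C@H](OC)[C@@H]1COC(C)(C)O1 | intermediate
3 | (2R)-2-[(4S)-2,2-dimethyl-1,3-dioxolan-4-yl]-2-methoxyacetaldehyde | O=C[C@H](OC)[C@@H]1COC(C)(C)O1 | intermediate
4 | methyl (2Z,4S)-4-[(4S)-2,2-dimethyl-1,3-dioxolan-4-yl]-4-methoxybut-2-enoate | COC(=O)/C=C\[C@H](OC)[C@@H]1COC(C)(C)O1 | intermediate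
5 | (2Z,4S)-4-[(4S)-2,2-dimethyl-1,3-dioxolan-4-yl]-4-methoxybut-2-en-1-ol | OC/C=C\[C@H](OC)[C@@H]1COC(C)(C)O1 | intermediate
6 | (2S,3S,4Z)-3-methoxyhex-4-ene-1,2,6-triol | OC/C=C\[C@H](OC)[C@@H](O)CO | intermediate
7 | (2S,3S,4Z)-3-methoxy-1,2,6-tris(triethylsilyloxy)hex-4-ene | CC[Si](CC)(CC)OC/C=C\[C@H](OC)[C@@H](O[Si](CC)(CC)CC)CO[Si](CC)(CC)CC | intermediate
8 | (2Z,4S,5R)-4-methoxy-5-(triethylsilyloxy)hex-2-enedial | O=C/C=C\[C@H](OC)[C@@H](O[Si](CC)(CC)CC)C=O | intermediate
9 | (1R,2R,5S,6S)-5-methoxy-6-(triethylsilyloxy)cyclohex-3-ene-1,2-diol | CO[C@H]1C=C[C@@H](O)[C@@H](O)[C@@H]1O[Si](CC)(CC)CC | intermediate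
10 | (4S,5S,6S)-6-hydroxy-4-methoxy-5-(triethylsilyloxy)cyclohex-2-en-1-one | CO[C@H]1C=CC(=O)[C@@H](O)[C@@H]1O[Si](CC)(CC)CC | intermediate
11 | (4S,5S,6S)-6-hydroxy-2-(hydroxymethyl)-4-methoxy-5-(triethylsilyloxy)cyclohex-2-en-1-one | CO[C@H]1C=C(CO)C(=O)[C@@H](O)[C@@H]1O[Si](CC)(CC)CC | intermediate
12 | [(3S,4R,5S)-5-(benzoyloxy)-3-methoxy-6-oxo-4-(triethylsilyloxy)cyclohex-1-en-1-yl]methyl benzoate | CO[C@H]1C=C(COC(=O)c2ccccc2)C(=O)[C@@H](OC(=O)c2ccccc2)[C@@H]1O[Si](CC)(CC)CC | intermediate
13 | [(3S,4R,5R,6S)-5-(benzoyloxy)-6-hydroxy-3-methoxy-4-(triethylsilyloxy)cyclohex-1-en-1-yl]methyl benzoate | CO[C@H]1C=C(COC(=O)c2ccccc2)[C@H](O)[C@@H](OC(=O)c2ccccc2)[C@@H]1O[Si](CC)(CC)CC | intermediate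
14 | [(3S,4R,5R,6S)-5-(benzoyloxy)-4,6-dihydroxy-3-methoxycyclohex-1-en-1-yl]methyl benzoate | CO[C@H]1C=C(COC(=O)c2ccccc2)[C@H](O)[C@@H](OC(=O)c2ccccc2)[C@@H]1O | target

Total step count: 12. Longest linear sequence: 12 steps (from 1).

**Steps most likely to fail**

Step 8 (ring closure). The allylic ketyl may take up a second electron before it cyclises, which would expel the neighbouring methoxy group or simply reduce the enal, and intermolecular coupling may compete. The fallback sets out from 8 and closes the same bond by a tin hydride radical chain (Bu3SnH, AIBN, benzene, 80 °C, slow addition), in which a neutral stannyloxy radical adds 6-exo to the other carbonyl and no carbanion can form. Hydrolysis of the tin alkoxides should give mainly the 1,2-trans diol (1R,2S,5S,6S)-5-methoxy-6-(triethylsilyloxy)cyclohex-3-ene-1,2-diol F1. Oxidation of F1 with MnO2 comes back to the route at 10.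

Step 7 (double oxidation). The amine base may isomerise the (Z)-enal to the (E)-enal or epimerise the centre next to the saturated aldehyde, and oxidative cleavage of one silyl ether may stall. The fallback sets out from 7 and separates deprotection from oxidation: HF·pyridine buffered with pyridine in THF at 0 °C should remove only the two primary silyl groups to give (2S,3S,4Z)-3-methoxy-2-(triethylsilyloxy)hex-4-ene-1,6-diol F2. Base-free oxidation of F2 with Dess–Martin periodinane and NaHCO3 in CH2Cl2 comes back to the route at 8.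

Step 10 (hydroxymethylation). The amine catalyst may instead promote enolisation on the ketol side, with β-elimination of the silyloxy group and aromatisation, or aldol reaction of formaldehyde at the ketol carbon. The fallback sets out from 10 and builds the C–C bond by cross-coupling: α-iodination with I2 and pyridine in CH2Cl2 should give (4S,5S,6S)-6-hydroxy-2-iodo-4-methoxy-5-(triethylsilyloxy)cyclohex-2-en-1-one F3. Stille coupling of F3 with Bu3SnCH2OH (Pd(PPh3)4, zerovalent palladium, CuI, dioxane, 60 °C) comes back to the route at 11.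

Further compounds
F1 | step 8 | (1R,2S,5S,6S)-5-methoxy-6-(triethylsilyloxy)cyclohex-3-ene-1,2-diol | CO[C@H]1C=C[C@H](O)[C@@H](O)[C@@H]1O[Si](CC)(CC)CC
F2 | step 7 | (2S,3S,4Z)-3-methoxy-2-(triethylsilyloxy)hex-4-ene-1,6-diol | OC/C=C\[C@H](OC)[C@@H](O[Si](CC)(CC)CC)CO
F3 | step 10 | (4S,5S,6S)-6-hydroxy-2-iodo-4-methoxy-5-(triethylsilyloxy)cyclohex-2-en-1-one | CO[C@H]1C=C(I)C(=O)[C@@H](O)[C@@H]1O[Si](CC)(CC)CC
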